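The data are calculated with constants of no real substance; scatter was added.

Slowness is what I see first: 20.0 h into the eta run, after its feed of 8.0 h has ended, X stands at 16.8 % of the Z charged.

| flask | Z | E | remark | time |
|---|---|---|---|---|
| theta | 0.34 M | 0.12 M (fed, over 8.0 h) | run made earlier; the fed solution adds 0.10 times the starting volume |  |
| eta | 0.34 M | 0.18 M (fed, over 8.0 h) | run made earlier; the fed solution adds 0.10 times the starting volume |  |
| flask | 0.34 M | 0.238 M (fed, over 8.0 h) | the fed solution adds 0.10 times the starting volume | 20 h |

| run | time / h | X / % | Z / % |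
|---|---|---|---|
| theta | 5.00 | 2.0 | 88.2 |
| theta | 8.00 | 5.2 | 84.3 |
| theta | 10.0 | 7.2 | 82.0 |
| theta | 15.0 | 10.5 | 77.4 |
| theta | 20.0 | 11.6 | 73.9 |
| eta | 5.00 | 3.0 | 88.1 |
| eta | 8.00 | 7.4 | 83.8 |
| eta | 10.0 | 9.5 | 79.7 |
| eta | 15.0 | 14.2 | 73.9 |
| eta | 20.0 | 16.8 | 70.0 |

(each reading ± 0.3 percentage points)

1. the moment within 20 h at which there is most X
2. the amount of X, in percent of the Z charged, at that time
3. the first time at which X reaches 6.3 %, in the same percent

- charges are per starting volume, the dose included; the dosed solution carries all of it
- the numbers in the tables scatter with a standard deviation of 0.3 percentage points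
- at the start none of Z is in solution
- a reading or a percentage of X counts all its forms, free or not

Does X follow the E charged? From theta to eta the charge of E rises by a factor of 1.50 and X at 20.0 h by 1.45, so I take strict proportion as the zero of my scale. Capture, the X standing at 20.0 h per E charged, counted one for one, reads 31.7 % in the eta run and 32.9 % in the theta run.

Does X peak before the limit? Between 15.0 h and 20.0 h the eta run still gains 2.6 percentage points and the theta run 1.1 points, against a scatter of 0.3 points, so I put the best moment in the flask at 20 h.

How much, then? In the flask E is the limiting reagent, 0.238 M against 0.34 M of Z, and capture gives 22.2 %. The level of 6.3 % in the flask corresponds to 4.76 % in the eta run, which straight interpolation between its readings at 5.00 h and 8.00 h reaches at 6.20 h.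

The forecast gives 20 h, 21.7 % and 6.4 h, an amount lower than mine and a time later than mine, saying “I expect the best point at the 20 h limit”.

The flask gives 21.0 % at 20.0 h, and X first reaches the level at 6.65 h.

    E → Q (k = 0.0980 h⁻¹)
    G ⇌ X, rate k2*(cs2 - [X]) while solid is left; crystals form when [X] > cs2 (solubility = 19.0 mM, k = 6.00 h⁻¹)
    Z ⇌ J, rate k3*(cs3 - [J]) while solid is left; crystals form when [J] > cs3 (solubility = 46.0 mM, k = 0.310 h⁻¹)
    J + E → X (k = 1.70 L mol⁻¹ h⁻¹)

Capture carried over gave the flask 22.2 %; the flask's own capture reads 30.0 %, with Q at 0.131 M and 9.4 % of E left at 20.0 h. The neighbouring flask, with Z cut to 0.14 M, keeps the E charge of the flask, so capture gives it 53.9 %. That neighbouring flask gives 51.1 %, a capture of 30.1 %, with Q at 0.131 M and 9.4 % of E left. At its end X, at 51.1 %, holds more of the Z charged than Z itself, which is down to 18.3 %.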